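Readings and results come from a simulation for substances that don't exist, and the scatter is random.

What I want to know of the 0.18 M flask is where Je and Jf stand at 5.0 d, whether it is still changing, and what remains of Je after a very long wait.

| flask | Ja | Jb | remark | time |
|---|---|---|---|---|
| ochre | 0.090 M | 0.80 equiv | run made earlier |  |
| amber | 0.14 M | 0.80 equiv | run made earlier |  |
| flask | 0.18 M | 0.800 equiv |  | 5.0 d |

- ochre (time / d: Je / %, Jf / %): 0.250: 21.5, 11.4; 0.417: 22.1, 18.2; 0.625: 20.9, 25.3; 1.04: 17.6, 34.9; 1.67: 14.7, 41.4; 3.00: 12.8, 44.3
- amber (time / d: Je / %, Jf / %): 0.500: 21.6, 22.7; 1.04: 16.5, 35.5; 1.67: 14.2, 41.2; 2.08: 13.3, 42.6; 2.50: 12.8, 42.8; 3.00: 12.1, 43.6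

(standard deviation of a reading: 0.3 percentage points)

- the state of affairs at 5.0 d: stopped, and by what, or still going (forward and back rates have come level / all of Ja has reacted / it is still moving)
- amount of Je at 5.0 d, in percent of the Ja charged
- amount of Jf at 5.0 d, in percent of the Ja charged
- amount of Je if the flask were left three thousand times as long, in percent of the Ja charged

- the earlier runs were read with a standard deviation of 0.3 percentage points
- the reaction counts as stopped when no species that holds the Ja changes by six tenths of a point or more over the second half of the time

If Je and Jf pass into one another, dividing the rate of one by the rate of the other removes the clock and leaves a number to carry, the split, [Jf]/[Je], which under thermodynamic control stops changing. The last readings of ochre and amber together give a reading of the split of 3.53, though the split is still climbing in the amber run. The sum Je + Jf at that time is 55.7 % in amber against 57.1 % in the more dilute ochre, so I suspect a slow leak that grows with concentration.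

I solve two extreme versions of the 0.18 M flask. If it froze at that sum and split, it would hold 12.3 % Je and 43.4 % Jf. If Je kept amber's late slope, it would reach 9.49 %. I expect the 0.18 M flask between them, because amber's Je is still falling but its slide has slowed. I commit to about 10.9 % Je, and to Jf between 38.5 %, its value at the split, and the frozen figure. I expect the 0.18 M flask still to be moving, since amber's Je lost 0.7 percentage points between its last two readings, and I expect Je, a share of a leaking sum, to tend towards zero after the very long wait.

The forecast, which speaks of “slow Je→Jf drift”, says it is still moving, with 10.8 % Je, 45.5 % Jf and 2 % Je after the long wait.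

For the 0.18 M flask the result is: it is still moving, with 11.3 % Je, 41.6 % Jf and 0.0356 % Je after the long wait.

    Je + Jc → Jg (k = 1.20 × 10⁻⁵ M⁻¹ s⁻¹)
    Jd ⇌ Jf (K = 2.30, k = 1.70 × 10⁻⁵ s⁻¹)
    Ja + Jb → Jd + Jc (k = 0.00220 M⁻¹ s⁻¹)
    Jd ⇌ Je (K = 0.650, k = 7.40 × 10⁻⁵ s⁻¹)

Jd and Jf relax by their step alone, both ways together, with a half-life of 0.329 d, short against the 5.0 d of the 0.18 M flask. The split of that flask at that time is 3.68, above the carried 3.53.

For the neighbour with 0.200 equiv of Jb, I scale amber's sum by the Jb charged to 13.9 % and split it by 3.53, which gives 3.07 % Je and 10.8 % Jf. That flask computes to 3.16 % Je and 11.3 % Jf.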